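**Strategy.** Everything rests on cutting the bond between C2 of the dihydrofuran ring and the ipso carbon of the syringyl ring. C2 sits between the ring oxygen O1 and the methyl-bearing stereocentre C3, so a C2 radical is oxygen-stabilised, planar and facially biased by the C3 methyl group. In one operation, nickel-catalysed decarboxylative arylation of a C2 carboxylic acid (through its redox-active ester) with a syringyl zinc reagent joins the two halves and erases and resets C2, funnelling either C2 epimer to the trans (2S,3S) isomer. The precursor is the cis acid from asymmetric hydrogenation of a benzofuran-2-carboxylate, which sets C3; the carboxyl group is a traceless handle.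

Key step: step 6

Remark: the sense of induction of the chiral catalysts (step 3 and its fallback) is assumed; the ligand antipode is used if the opposite face is delivered.

**Step 1**
Reactants: 1 1-(2-hydroxy-3-methoxyphenyl)ethan-1-one
Product: 2 1-(5-bromo-2-hydroxy-3-methoxyphenyl)ethan-1-one
Conditions: NBS, MeCN, 0 °C → rt
Reagents that add atoms: N-bromosuccinimide, O=C1CCC(=O)N1Br
Why: Electrophilic aromatic bromination goes para to the free OH (C5), since both ortho positions are occupied and the acetyl group directs meta to the same carbon.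

**Step 2**
Reactants: 2 1-(5-bromo-2-hydroxy-3-methoxyphenyl)ethan-1-one, 3 ethyl bromoacetate
Product: 5 ethyl 5-bromo-7-methoxy-3-methyl-1-benzofuran-2-carboxylate, via aryloxyacetate 4 (not isolated)
Conditions: K2CO3, DMF, 60 °C, then 130 °C
Reagents that add atoms: none
Why: Williamson O-alkylation gives 4, whose ester enolate adds to the ortho ketone (intramolecular aldol, 5-exo-trig) and dehydrates to the aromatic benzofuran in a Rap–Stoermer-type annulation that places the ketone methyl at C3 and the ester at C2.

**Step 3**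
Reactants: 5 ethyl 5-bromo-7-methoxy-3-methyl-1-benzofuran-2-carboxylate
Product: 6 ethyl (2R,3S)-5-bromo-7-methoxy-3-methyl-2,3-dihydro-1-benzofuran-2-carboxylate (cis)
Conditions: [Ru(cod)(2-methylallyl)2] (5 mol %), (S,S)-SINpEt·HBF4 (10 mol %), KOtBu (cat.), H2 (60 bar), hexane/toluene, 40 °C
Reagents that add atoms: none
Why: Catalytic asymmetric hydrogenation of a benzofuran with a chiral Ru–NHC catalyst should add H2 syn to one face of the acrylate-like C2=C3 bond, giving the cis ester and setting C3 as S under ligand control, while the C2 centre formed alongside is provisional.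

**Step 4**
Reactants: 6 ethyl (2R,3S)-5-bromo-7-methoxy-3-methyl-2,3-dihydro-1-benzofuran-2-carboxylate, 7 4,4,5,5-tetramethyl-2-[(E)-prop-1-en-1-yl]-1,3,2-dioxaborolane
Product: 9 (2R,3S)-7-methoxy-3-methyl-5-[(E)-prop-1-en-1-yl]-2,3-dihydro-1-benzofuran-2-carboxylic acid, via propenyl ester 8 (not isolated)
Conditions: Pd(dppf)Cl2 (3 mol %), K2CO3, 1,4-dioxane/H2O, 80 °C; then LiOH·H2O, 40 °C; 1 M HCl work-up
Reagents that add atoms: lithium hydroxide, [Li+].[OH-]
Why: Suzuki–Miyaura coupling of the aryl bromide with the alkenyl boronate keeps the E geometry and hydroxide then saponifies the ethyl ester in the same pot; C3 is not acidic and stays untouched, and any epimerisation at C2 is immaterial.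

**Step 5**
Reactants: 10 4-bromo-2,6-dimethoxyphenol
Product: 11 (4-bromo-2,6-dimethoxyphenoxy)(tert-butyl)dimethylsilane
Conditions: TBSCl, imidazole, DMF, rt
Reagents that add atoms: tert-butyldimethylsilyl chloride, CC(C)(C)[Si](C)(C)Cl
Why: Imidazole-promoted silylation masks the acidic phenol so that the bromide can be turned into an organometallic reagent.

**Step 6**
Reactants: 9 (2R,3S)-7-methoxy-3-methyl-5-[(E)-prop-1-en-1-yl]-2,3-dihydro-1-benzofuran-2-carboxylic acid, 11 (4-bromo-2,6-dimethoxyphenoxy)(tert-butyl)dimethylsilane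
Product: 15 tert-butyl{4-[(2S,3S)-7-methoxy-3-methyl-5-[(E)-prop-1-en-1-yl]-2,3-dihydro-1-benzofuran-2-yl]-2,6-dimethoxyphenoxy}dimethylsilane, via aryllithium 12 (not isolated), via arylzinc chloride 13 (not isolated), via N-hydroxyphthalimide ester 14 (not isolated)
Conditions: 9, N-hydroxyphthalimide, DIC, DMAP (cat.), CH2Cl2, rt, then evaporate; 11, n-BuLi, THF, −78 °C, then ZnCl2, −78 °C → rt; combine, NiCl2·glyme (20 mol %), 4,4′-di-tert-butyl-2,2′-bipyridine (40 mol %), THF/DMF, rt
Reagents that add atoms: none
Why: DIC couples 9 with N-hydroxyphthalimide to the redox-active ester 14 while Br/Li exchange on 11 and transmetalation give 13; an aryl–Ni(I) species formed from 13 transfers an electron to 14, which loses phthalimide anion and CO2 to give the C2 radical, and capture by aryl–nickel followed by reductive elimination from Ni(III) forms the C2–aryl bond. The closest known reaction type is the nickel-catalysed decarboxylative Negishi-type arylation of N-hydroxyphthalimide esters, which is established for α-oxy acids such as tetrahydrofuran-2-carboxylic and furanosyl acids. No ring is closed. The new stereocentre C2 is controlled by the adjacent C3 methyl group: the radical is α to O1 and essentially planar, so the configuration of the acid is erased and the bulky aryl–nickel fragment should bond to the face anti to the methyl group on the rigid benzo-fused five-membered ring, giving the trans (2S,3S) isomer as in 1,2-trans-selective C-aryl furanoside couplings. The step needs trans selectivity and C–C coupling faster than β-hydride elimination to the aromatic benzofuran or radical addition to the propenyl group; fast reductive elimination from Ni(III) and the poor acceptor character of the electron-rich 1,2-disubstituted styrene should secure this, and any minor cis isomer is removed by chromatography of 15.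

**Step 7**
Reactants: 15 tert-butyl{4-[(2S,3S)-7-methoxy-3-methyl-5-[(E)-prop-1-en-1-yl]-2,3-dihydro-1-benzofuran-2-yl]-2,6-dimethoxyphenoxy}dimethylsilane
Product: 16 odoratisol A, 4-[(2S,3S)-7-methoxy-3-methyl-5-[(E)-prop-1-en-1-yl]-2,3-dihydro-1-benzofuran-2-yl]-2,6-dimethoxyphenol
Conditions: TBAF, AcOH, THF, 0 °C
Reagents that add atoms: none
Why: Fluoride cleaves the aryl silyl ether, and the acetic acid buffer keeps the liberated phenol protonated so that the p-hydroxybenzyl ether at C2 does not open through a quinone methide and both stereocentres stay intact.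

**Compound list**
1 | 1-(2-hydroxy-3-methoxyphenyl)ethan-1-one | CC(=O)c1cccc(OC)c1O | starting material
2 | 1-(5-bromo-2-hydroxy-3-methoxyphenyl)ethan-1-one | CC(=O)c1cc(Br)cc(OC)c1O | intermediate
3 | ethyl bromoacetate | CCOC(=O)CBr | starting material
4 | ethyl 2-(2-acetyl-4-bromo-6-methoxyphenoxy)acetate | CCOC(=O)COc1c(OC)cc(Br)cc1C(C)=O | intermediate (not isolated)
5 | ethyl 5-bromo-7-methoxy-3-methyl-1-benzofuran-2-carboxylate | CCOC(=O)c1oc2c(OC)cc(Br)cc2c1C | intermediate
6 | ethyl (2R,3S)-5-bromo-7-methoxy-3-methyl-2,3-dihydro-1-benzofuran-2-carboxylate (cis) | Brc1cc(OC)c2c(c1)[C@H](C)[C@H](C(=O)OCC)O2 | intermediate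
7 | 4,4,5,5-tetramethyl-2-[(E)-prop-1-en-1-yl]-1,3,2-dioxaborolane | C/C=C/B1OC(C)(C)C(C)(C)O1 | starting material
8 | ethyl (2R,3S)-7-methoxy-3-methyl-5-[(E)-prop-1-en-1-yl]-2,3-dihydro-1-benzofuran-2-carboxylate | C/C=C/c1cc(OC)c2c(c1)[C@H](C)[C@H](C(=O)OCC)O2 | intermediate (not isolated)
9 | (2R,3S)-7-methoxy-3-methyl-5-[(E)-prop-1-en-1-yl]-2,3-dihydro-1-benzofuran-2-carboxylic acid (cis) | C/C=C/c1cc(OC)c2c(c1)[C@H](C)[C@H](C(=O)O)O2 | intermediate
10 | 4-bromo-2,6-dimethoxyphenol | COc1cc(Br)cc(OC)c1O | starting material
11 | (4-bromo-2,6-dimethoxyphenoxy)(tert-butyl)dimethylsilane | COc1cc(Br)cc(OC)c1O[Si](C)(C)C(C)(C)C | intermediate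
12 | {4-[(tert-butyldimethylsilyl)oxy]-3,5-dimethoxyphenyl}lithium | [Li]c1cc(OC)c(O[Si](C)(C)C(C)(C)C)c(OC)c1 | intermediate (not isolated)
13 | {4-[(tert-butyldimethylsilyl)oxy]-3,5-dimethoxyphenyl}zinc chloride | Cl[Zn]c1cc(OC)c(O[Si](C)(C)C(C)(C)C)c(OC)c1 | intermediate (not isolated)
14 | 1,3-dioxoisoindolin-2-yl (2R,3S)-7-methoxy-3-methyl-5-[(E)-prop-1-en-1-yl]-2,3-dihydro-1-benzofuran-2-carboxylate | C/C=C/c1cc(OC)c2c(c1)[C@H](C)[C@H](C(=O)ON1C(=O)c3ccccc3C1=O)O2 | intermediate (not isolated)
15 | tert-butyl{4-[(2S,3S)-7-methoxy-3-methyl-5-[(E)-prop-1-en-1-yl]-2,3-dihydro-1-benzofuran-2-yl]-2,6-dimethoxyphenoxy}dimethylsilane | C/C=C/c1cc(OC)c2c(c1)[C@H](C)[C@@H](c1cc(OC)c(O[Si](C)(C)C(C)(C)C)c(OC)c1)O2 | intermediate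
16 | odoratisol A, 4-[(2S,3S)-7-methoxy-3-methyl-5-[(E)-prop-1-en-1-yl]-2,3-dihydro-1-benzofuran-2-yl]-2,6-dimethoxyphenol | C/C=C/c1cc(OC)c2c(c1)[C@H](C)[C@@H](c1cc(OC)c(O)c(OC)c1)O2 | target

Total step count: 7. Longest linear sequence: 6 (steps 1, 2, 3, 4, 6, 7).

**Steps most likely to fail**

Step 6. The C2–nickel intermediate may undergo β-hydride elimination with aromatisation to a benzofuran, or the small C3 methyl group may discriminate the two faces of the radical too weakly, eroding trans selectivity. The fallback replaces the radical coupling by a polar one and sets out from 9. Oxidative decarboxylation with Pb(OAc)4, catalytic Cu(OAc)2 and pyridine in benzene should give the anomeric acetate (3S)-7-methoxy-3-methyl-5-[(E)-prop-1-en-1-yl]-2,3-dihydro-1-benzofuran-2-yl acetate F1. Ionisation of F1 with BF3·OEt2 in CH2Cl2 at −78 °C in the presence of excess commercial 2,6-dimethoxyphenol (COc1cccc(OC)c1O) should then give a Friedel–Crafts C-arylation at the free para position of the phenol through the cyclic oxocarbenium ion. The aryl group enters anti to the methyl group, and because the resulting p-hydroxybenzyl ether can re-ionise, the reaction should converge on the more stable trans isomer. This fallback comes back to the route at 16 without a protecting group.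

Step 3. The tetrasubstituted, aromatic C2=C3 bond may react sluggishly or with poor facial selectivity, and hydrodebromination may compete. The fallback sets C3 by conjugate reduction of a non-aromatic enoate and sets out from 2. Wittig olefination and lactonisation with ethyl (triphenylphosphoranylidene)acetate in refluxing N,N-diethylaniline should give 6-bromo-8-methoxy-4-methyl-2H-chromen-2-one F2. Copper hydride asymmetric conjugate reduction (Cu(OAc)2, DTBM-SEGPHOS, PMHS, t-BuOH, toluene) should give (R)-6-bromo-8-methoxy-4-methylchroman-2-one F3. Bromination of the lactone enolate (LiHMDS, then NBS, THF, −78 °C) should give (4S)-3,6-dibromo-8-methoxy-4-methylchroman-2-one F4 as C3 epimers. Hydroxide (NaOH, aqueous THF) opens the lactone and the phenoxide displaces the α-bromide, contracting the ring to (3S)-5-bromo-7-methoxy-3-methyl-2,3-dihydro-1-benzofuran-2-carboxylic acid F5 as C2 epimers. Suzuki–Miyaura coupling of F5 with 7 under the conditions of step 4 comes back to the route at 9, formed together with its C2 epimer (2S,3S)-7-methoxy-3-methyl-5-[(E)-prop-1-en-1-yl]-2,3-dihydro-1-benzofuran-2-carboxylic acid F6, which is equally competent in step 6.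

Step 2. The intramolecular aldol condensation onto the hindered aryl ketone may stall at the aryloxyacetate, with ester hydrolysis competing under the hot basic conditions. The fallback builds the benzofuran by ring contraction of a coumarin and sets out from 2. The coumarin 6-bromo-8-methoxy-4-methyl-2H-chromen-2-one F2, made as above, is brominated at C3 (Br2, AcOH, rt) to 3,6-dibromo-8-methoxy-4-methyl-2H-chromen-2-one F7. Perkin rearrangement (NaOH, EtOH/H2O, reflux) should give 5-bromo-7-methoxy-3-methyl-1-benzofuran-2-carboxylic acid F8. Fischer esterification (EtOH, H2SO4, reflux) comes back to the route at 5.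

**Further compounds**
F1 | step 6 | (3S)-7-methoxy-3-methyl-5-[(E)-prop-1-en-1-yl]-2,3-dihydro-1-benzofuran-2-yl acetate (anomeric mixture) | C/C=C/c1cc(OC)c2c(c1)[C@H](C)C(OC(C)=O)O2
F2 | step 3 | 6-bromo-8-methoxy-4-methyl-2H-chromen-2-one | Cc1cc(=O)oc2c(OC)cc(Br)cc12
F3 | step 3 | (R)-6-bromo-8-methoxy-4-methylchroman-2-one | Brc1cc(OC)c2c(c1)[C@H](C)CC(=O)O2
F4 | step 3 | (4S)-3,6-dibromo-8-methoxy-4-methylchroman-2-one (C3 epimers) | Brc1cc(OC)c2c(c1)[C@H](C)C(Br)C(=O)O2
F5 | step 3 | (3S)-5-bromo-7-methoxy-3-methyl-2,3-dihydro-1-benzofuran-2-carboxylic acid (C2 epimers) | Brc1cc(OC)c2c(c1)[C@H](C)C(C(=O)O)O2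
F6 | step 3 | (2S,3S)-7-methoxy-3-methyl-5-[(E)-prop-1-en-1-yl]-2,3-dihydro-1-benzofuran-2-carboxylic acid (trans) | C/C=C/c1cc(OC)c2c(c1)[C@H](C)[C@@H](C(=O)O)O2
F7 | step 2 | 3,6-dibromo-8-methoxy-4-methyl-2H-chromen-2-one | Cc1c(Br)c(=O)oc2c(OC)cc(Br)cc12
F8 | step 2 | 5-bromo-7-methoxy-3-methyl-1-benzofuran-2-carboxylic acid | Cc1c(C(=O)O)oc2c(OC)cc(Br)cc12
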